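**Retrosynthetic overview**
1. Both aldehydes are unmasked in the last step: the formyl group of the α-formyl ester from a nitromethyl group (Nef reaction), the enal from its dimethyl acetal. This keeps the epimerisable α-formyl ester centre fixed until the end.
2. The bond between the two stereocentres, both stereocentres (anti) and the phenethyl ester come from one NHC-catalysed three-component coupling of a 2,4-dienal, a β-nitroacrylate and the free hydroxyarene alcohol.
3. The dienal comes from an α-iodo enal acetal by Heck vinylation with acrolein; the (E)-ethylidene geometry is fixed in the first step by α-iodination of a simple enal.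
4. No ring is formed in the route; the only ring, the catechol, is bought.

Assumption 1: the SMILES is taken literally, (3S) at the branching carbon and (2S) at the α-formyl ester carbon. By the CIP rules natural oleuropein would give (3R) in this open dialdehyde, so a de novo asymmetric route is used and not a semisynthesis.
Assumption 2: the triazolium precatalyst in step 4 is used as the enantiomer that delivers the (3S) centre; both antipodes are commercial.

**Route**

Step 1
Reactants: 1 (E)-but-2-enal (crotonaldehyde)
Product: 2 (Z)-2-iodobut-2-enal
Conditions: I2, K2CO3, 4-(dimethylamino)pyridine (20 mol%), THF/H2O 1:1, rt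
Reagents that add atoms: iodine, [I][I]
Why: DMAP-catalysed α-iodination of an enal (a Morita–Baylis–Hillman-type addition–iodination–elimination) is a standard entry to α-iodoenals and gives the thermodynamically preferred Z isomer in which the methyl group is anti to the formyl group, which fixes the ethylidene geometry of the target.

Step 2
Reactants: 2 (Z)-2-iodobut-2-enal
Product: 3 (Z)-2-iodo-1,1-dimethoxybut-2-ene
Conditions: HC(OMe)3, MeOH, p-toluenesulfonic acid (2 mol%), rt
Reagents that add atoms: trimethyl orthoformate, COC(OC)OC
Why: Acid-catalysed acetalisation driven by the orthoester masks the only aldehyde present without touching the alkenyl iodide or its geometry, so that the aldehyde introduced in step 3 is the sole site for carbene activation in step 4.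

Step 3
Reactants: 3 (Z)-2-iodo-1,1-dimethoxybut-2-ene; 4 prop-2-enal (acrolein)
Product: 5 (2E,4E)-4-(dimethoxymethyl)hexa-2,4-dienal
Conditions: Pd(OAc)2 (5 mol%), Bu4NCl, NaHCO3, DMF, 40 °C
Reagents that add atoms: none
Why: Ligand-free Mizoroki–Heck vinylation under phase-transfer (Jeffery) conditions couples alkenyl iodides to acrolein near room temperature with retention at the iodide-bearing alkene and E selectivity in the new one, giving the 2E,4E-dienal.

Step 4
Reactants: 5 (2E,4E)-4-(dimethoxymethyl)hexa-2,4-dienal; 6 methyl (E)-3-nitroprop-2-enoate; 7 hydroxytyrosol [2-(3,4-dihydroxyphenyl)ethanol]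
Product: 8 2-(3,4-dihydroxyphenyl)ethyl (3S,4E)-4-(dimethoxymethyl)-3-[(2S)-1-methoxy-3-nitro-1-oxopropan-2-yl]hex-4-enoate
Conditions: cis-5a,10b-dihydro-2-(2,4,6-trimethylphenyl)-4H,6H-indeno[2,1-b][1,2,4]triazolo[4,3-d][1,4]oxazin-2-ium chloride (10 mol%) of the handedness that gives 8, NaOAc (20 mol%), THF, 0 °C to rt, argon
Reagents that add atoms: none
Why: NHC-catalysed homoenolate Michael addition to a nitroalkene with redox esterification: the chiral carbene makes the β-carbon of enal 5 nucleophilic, it attacks the carbon β to the nitro group of 6 in the anti-selective, catalyst-controlled C–C bond formation that sets both stereocentres at once, and the acyl donor formed is captured by the primary hydroxyl of 7 in preference to its less nucleophilic phenols.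

Step 5
Reactants: 8 2-(3,4-dihydroxyphenyl)ethyl (3S,4E)-4-(dimethoxymethyl)-3-[(2S)-1-methoxy-3-nitro-1-oxopropan-2-yl]hex-4-enoate
Product: 11 2-(3,4-dihydroxyphenyl)ethyl (3S,4E)-4-formyl-3-[(2S)-1-methoxy-1,3-dioxopropan-2-yl]hex-4-enoate (target), via trilithium nitronate 9 (not isolated), via acetal aldehyde 10 (not isolated)
Conditions: LiN(SiMe3)2 (3.1 equiv), THF, −78 °C; cannulate into aq. TiCl3 (6 equiv)/NH4OAc (pH 5–6), 0 °C; extract; then dilute HCl, THF/H2O, 0 °C, 15 min
Reagents that add atoms: water, O
Why: McMurry-type reductive Nef reaction followed by acetal hydrolysis: the nitronate (the most acidic C–H is deprotonated, so the neighbouring stereocentre is not enolised) is converted by aqueous trivalent titanium at pH 5–6 into the aldehyde, and brief dilute acid then frees the enal from its allylic dimethyl acetal, no stereocentre being formed or inverted.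

**Compound list**

1 | (E)-but-2-enal (crotonaldehyde) | C/C=C/C=O | starting material
2 | (Z)-2-iodobut-2-enal | C/C=C(\I)C=O | intermediate
3 | (Z)-2-iodo-1,1-dimethoxybut-2-ene | C/C=C(\I)C(OC)OC | intermediate
4 | prop-2-enal (acrolein) | C=CC=O | starting material
5 | (2E,4E)-4-(dimethoxymethyl)hexa-2,4-dienal | C/C=C(/C(OC)OC)\C=C\C=O | intermediate
6 | methyl (E)-3-nitroprop-2-enoate (methyl 3-nitroacrylate) | COC(=O)/C=C/[N+](=O)[O-] | starting material
7 | hydroxytyrosol, 2-(3,4-dihydroxyphenyl)ethanol | OCCc1ccc(O)c(O)c1 | starting material
8 | 2-(3,4-dihydroxyphenyl)ethyl (3S,4E)-4-(dimethoxymethyl)-3-[(2S)-1-methoxy-3-nitro-1-oxopropan-2-yl]hex-4-enoate | C/C=C(/C(OC)OC)[C@@H](CC(=O)OCCc1ccc(O)c(O)c1)[C@@H](C[N+](=O)[O-])C(=O)OC | intermediate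
9 | trilithium salt of 8: nitronate at the former nitromethyl carbon, both phenols as phenoxides, (3S) and (2S) unchanged (not isolated) | [Li+].[Li+].[Li+].C/C=C(/C(OC)OC)[C@@H](CC(=O)OCCc1ccc([O-])c([O-])c1)[C@@H](C=[N+]([O-])[O-])C(=O)OC | intermediate
10 | 2-(3,4-dihydroxyphenyl)ethyl (3S,4E)-4-(dimethoxymethyl)-3-[(2S)-1-methoxy-1,3-dioxopropan-2-yl]hex-4-enoate (not isolated) | C/C=C(/C(OC)OC)[C@@H](CC(=O)OCCc1ccc(O)c(O)c1)[C@@H](C=O)C(=O)OC | intermediate
11 | 2-(3,4-dihydroxyphenyl)ethyl (3S,4E)-4-formyl-3-[(2S)-1-methoxy-1,3-dioxopropan-2-yl]hex-4-enoate | C/C=C(/C=O)[C@@H](CC(=O)OCCc1ccc(O)c(O)c1)[C@@H](C=O)C(=O)OC | target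

**Totals**

Total step count: 5. Longest linear sequence: 5 steps (1 → 2 → 3 → 5 → 8 → 11).

**Steps most likely to fail and fallbacks**

Step 4 is the least certain step. The partner combination has no direct precedent: the dienal has a hindered β-carbon, the nitroacrylate is very electrophilic, and the alcohol is used in near-stoichiometric amount and not as solvent. The Stetter pathway, phenol acylation and a poor anti/syn ratio are the expected failure modes. The fallback sets out from 5 and comes back at 10. Enal 5, the sodium enolate of methyl 3-oxopropanoate and 3,3',5,5'-tetra-tert-butyl-4,4'-diphenoquinone as hydride acceptor are combined under (5aR,10bS)-triazolium salt/NaOAc catalysis (the salt being the aminoindanol-derived N-mesityl triazolium chloride). This oxidative carbene-catalysed [3+3] annulation (conjugate addition of the enolate, then enol lactonisation) gives the enol δ-lactone methyl (4R)-4-[(1E)-1-(dimethoxymethyl)prop-1-en-1-yl]-2-oxo-3,4-dihydro-2H-pyran-5-carboxylate F1, which carries only the later C-3 centre. Acyl transfer from this enol ester to the primary hydroxyl of 7 under the same triazolium/NaOAc catalysis opens the ring, and the released enol ketonises to 10. In this variant the α-formyl ester centre is fixed only by substrate-controlled protonation. The route then continues with the acetal hydrolysis of step 5.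

Step 5 is the second risk. The Nef reaction has to run beside a free catechol, and the product is an α-formyl ester that enolises easily, so C-2 of the side chain can epimerise. It can also close onto the enal aldehyde as a hemiacetal or add to the enal as an oxa-Michael donor. The product must be kept cold, near neutral, and used at once. The fallback sets out from 8 and comes back at 11. The nitronate 9 is formed as before and is added to H2SO4/MeOH at −40 °C (solvolytic Nef). This gives the bis-acetal 2-(3,4-dihydroxyphenyl)ethyl (3S,4E)-4-(dimethoxymethyl)-3-[(2S)-1,3,3-trimethoxy-1-oxopropan-2-yl]hex-4-enoate F2, which can be purified and stored. Both acetals are then hydrolysed in one operation with cold aqueous formic acid to give 11.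

Step 3 is the third risk: acrolein polymerises, the alkenyl iodide is 1,1-disubstituted and hindered, and the acetal can be lost. The fallback sets out from 3 and comes back at 5. Iodine–lithium exchange on 3 (t-BuLi, Et2O, −78 °C) gives the configurationally stable (E)-(1,1-dimethoxybut-2-en-2-yl)lithium F3. It adds to the aldehyde of 3-(dimethylamino)acrolein to give lithium (1E,4E)-1-(dimethylamino)-4-(dimethoxymethyl)hexa-1,4-dien-3-olate F4. Work-up with aqueous NH4Cl at pH 5 eliminates dimethylamine and delivers the (2E,4E)-dienal 5 by vinylogous formylation.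

**Further compounds**

F1 | step 4 | methyl (4R)-4-[(1E)-1-(dimethoxymethyl)prop-1-en-1-yl]-2-oxo-3,4-dihydro-2H-pyran-5-carboxylate | C/C=C(/C(OC)OC)[C@H]1CC(=O)OC=C1C(=O)OC
F2 | step 5 | 2-(3,4-dihydroxyphenyl)ethyl (3S,4E)-4-(dimethoxymethyl)-3-[(2S)-1,3,3-trimethoxy-1-oxopropan-2-yl]hex-4-enoate | C/C=C(/C(OC)OC)[C@@H](CC(=O)OCCc1ccc(O)c(O)c1)[C@@H](C(OC)OC)C(=O)OC
F3 | step 3 | (E)-(1,1-dimethoxybut-2-en-2-yl)lithium | C/C=C(\[Li])C(OC)OC
F4 | step 3 | lithium (1E,4E)-1-(dimethylamino)-4-(dimethoxymethyl)hexa-1,4-dien-3-olate (racemic at C-3) | C/C=C(/C(OC)OC)C(O[Li])/C=C/N(C)C
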